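Count target against partner.

| flask | solid substrate | partner | temperature | remark | time |
|---|---|---|---|---|---|
| maple | 0.10 M | 0.055 M | 48 °C | run made earlier |  |
| ash | 0.10 M | 0.083 M | 75 °C | run made earlier |  |
| cedar | 0.15 M | 0.11 M | 48 °C | run made earlier |  |
| violet | 0.10 M | 0.110 M | 35 °C |  | 2.5 min |
| green | 0.10 M | 0.110 M | 60 °C |  | 2.5 min |
| teal | 0.10 M | 0.110 M | 85 °C |  | 2.5 min |

| run | time / s | target / % | solid substrate / % |
|---|---|---|---|
| maple | 10.0 | 9.7 | 0.1 |
| maple | 12.0 | 11.6 | 0.7 |
| maple | 20.0 | 16.4 | 0 |
| maple | 30.0 | 17.8 | 0.1 |
| maple | 50.0 | 16.3 | 0.1 |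
| ash | 10.0 | 15.9 | 0.1 |
| ash | 12.0 | 17.0 | 0 |
| cedar | 10.0 | 13.0 | 26.6 |
| cedar | 12.0 | 15.6 | 19.7 |
| cedar | 25.0 | 23.3 | 0 |
| cedar | 50.0 | 22.1 | 1.4 |

(readings scatter by 0.5 percentage points)

- as a solid, counted per litre of solution: solid substrate
- the analysis behind the earlier runs scatters by 0.5 percentage points, standard deviation
- at the start none of the solid substrate is in solution
- what has only dissolved of solid substrate counts as not reacted

* the flask that comes out highest in amount of target, in percent of the solid substrate charged, or "all alike" when all lie within 1.5 percentage points (violet / green / teal / all alike)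
* target at the end, in percent of the solid substrate charged, violet
* target at the end, in percent of the solid substrate charged, green
* target at the end, in percent of the solid substrate charged, teal

In maple the target curve peaks at a reading of 17.8%, which is 0.324 per partner charged. I carry this partner yield Y, target at the level of its curve per partner charged. Cedar reads 0.318 at a different charge, and in both runs partner is the limiting reagent by charge. Hotter ash stands at 17.0% at its last reading, which I take as its level, so its Y of 0.205 is lower. I assume ln Y runs straight with temperature, and I stretch that line past both ends and to flasks charged with more partner than solid substrate: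

Y(T) = Y(maple) × (Y(ash)/Y(maple))^((T − T(maple))/(T(ash) − T(maple)))

violet 0.403, green 0.264, teal 0.173

level = Y × [partner] / [solid substrate], as charged

violet 44.4%, green 29.0%, teal 19.0%

Now the curve, reckoned by the fraction f of the level still unmade. At 12.0 s maple has f = 0.348 and cedar 0.330, so:

τ = −t / ln f = 11.4 s

For violet's cooler bath I allow 4 times that, 45.5 s. I place the knee of violet's curve there, where its opening slope reaches the level in my reckoning. At 2.5 min, f is 0.0370, which puts violet at 42.7%. Maple sags to 16.3% after its peak; I assume that belongs to partner-short flasks and hold the level flat. I expect violet highest.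

The forecast also names violet, but at 29%, 18% and 4%, each below my figures, reasoning that “Green loses over half, and teal loses nearly everything”.

The flasks give 41.5% in violet, 27.9% in green and 17.6% in teal, so violet is highest.

    starting material + partner → target (k = 0.734 L mol⁻¹ s⁻¹, Ea = 40.0 kJ mol⁻¹)
    starting material + partner → isomer of the product (k = 0.514 L mol⁻¹ s⁻¹, Ea = 65.0 kJ mol⁻¹)
    starting material + partner → second isomer (k = 0.0410 L mol⁻¹ s⁻¹, Ea = 75.0 kJ mol⁻¹)
    solid substrate ⇌ starting material, rate k4*(cs4 - [starting material]) while solid is left; crystals form when [starting material] > cs4 (solubility = 0.0970 M, k = 0.253 s⁻¹)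
    partner → decomposition product (k = 7.45 × 10⁻⁵ s⁻¹, Ea = 117 kJ mol⁻¹)
    starting material + target → side product (k = 0.846 L mol⁻¹ s⁻¹, Ea = 61.0 kJ mol⁻¹)
    (constants at 60 °C)

Violet's result at 2.50 min makes Y 0.377, against the 0.403 I reckoned. A neighbour flask keeps violet's partner and temperature but is charged with 0.17 M of solid substrate. The same Y gives it 24.4% of that larger charge. The flask gives 20.1%, which is lower. At 2.50 min it still holds 16.0% of the solid substrate charged as starting material and 7.34% of its partner charge, and side product, which counts as two in every percentage, is its largest share at 48.2%.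

The readings are calculated for substances that don't exist.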